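The route disconnects the four phenolic C–O bonds at positions 2 and 6 of ring A and positions 4 and 6 of ring B. In the target each acyl-bearing carbon (position 1 of ring A, butanoyl; position 5 of ring B, propanoyl) lies between two hydroxylated carbons, and these four carbons are the only ring positions not occupied by the two methyls, the bridging methylene, the ring A methoxy or the ring B para hydroxyl. One ketone-directed palladium C–H oxidation should therefore turn diarylmethane 9, whose only aromatic hydrogens sit at exactly these sites, into the target. Compound 9 is assembled from two para-acylated cresol units by Friedel–Crafts chemistry.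

Key step: step 5

Remark on the chemistry: ring A is the butanoyl ring, numbered from its acyl-bearing carbon as position 1 (methyl on position 3, methoxy on position 4, bridge on position 5). Ring B is the propanoyl ring, numbered from its bridge-bearing carbon as position 1 (hydroxyl on position 2, methyl on position 3, acyl on position 5). It is assumed that the ring B position 2 phenol needs no separate protection, since it is esterified in the key-step medium before the oxidant is added and freed again in the aqueous work-up.

Step 1
Reactants: 1 2-methylanisole; 2 butanoyl chloride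
Product: 3 1-(4-methoxy-3-methylphenyl)butan-1-one
Conditions: AlCl3 (1.2 equiv), CH2Cl2, 0 °C → rt; aq. HCl
Reagents that add atoms: none
Why: Friedel–Crafts acylation goes para to the methoxy group, the strongest donor on the ring, and the low temperature keeps AlCl3 from cleaving the methyl ether.

Step 2
Reactants: 3 1-(4-methoxy-3-methylphenyl)butan-1-one
Product: 4 1-[3-(chloromethyl)-4-methoxy-5-methylphenyl]butan-1-one
Conditions: (CH2O)n (1.5 equiv), conc. aq. HCl, 50 °C (closed system)
Reagents that add atoms: formaldehyde (as paraformaldehyde), C=O; hydrogen chloride, Cl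
Why: Blanc chloromethylation should attack the only free carbon still activated by the methoxy group (ortho to it, meta to the ketone), since the two other free carbons are ortho to the deactivating acyl group.

Step 3
Reactants: 5 2-methylphenol; 6 propanoyl chloride
Product: 8 1-(4-hydroxy-3-methylphenyl)propan-1-one, via 2-methylphenyl propanoate 7 (not isolated)
Conditions: AlCl3 (2.5 equiv), PhNO2, 0 → 25 °C, one pot; aq. HCl
Reagents that add atoms: none
Why: O-acylation of the phenol is followed by an AlCl3-mediated Fries rearrangement, which at room temperature in nitrobenzene favours migration of the acyl group to the unhindered carbon para to oxygen.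

Step 4
Reactants: 4 1-[3-(chloromethyl)-4-methoxy-5-methylphenyl]butan-1-one; 8 1-(4-hydroxy-3-methylphenyl)propan-1-one (1.5 equiv)
Product: 9 1-[3-[(5-butanoyl-2-methoxy-3-methylphenyl)methyl]-4-hydroxy-5-methylphenyl]propan-1-one
Conditions: ZnCl2 (1.0 equiv), ClCH2CH2Cl, 70 °C
Reagents that add atoms: none
Why: In this Friedel–Crafts benzylation ZnCl2 ionises the benzylic chloride and the phenol can be attacked only at its one free carbon ortho to the hydroxyl (its two other free carbons flank the ketone), while neither 4 nor product 9 has an activated free ring position for over-alkylation.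

Step 5
Reactants: 9 1-[3-[(5-butanoyl-2-methoxy-3-methylphenyl)methyl]-4-hydroxy-5-methylphenyl]propan-1-one
Product: 12 1-[3-[(3-butanoyl-2,4-dihydroxy-6-methoxy-5-methylphenyl)methyl]-2,4,6-trihydroxy-5-methylphenyl]propan-1-one, via aryl mono(trifluoroacetate) 10 (not isolated), via pentakis(trifluoroacetate) 11 (not isolated)
Conditions: CF3CO2H–(CF3CO)2O (4:1), 25 °C, 30 min; then Pd(OAc)2 (20 mol%), K2S2O8 (6 equiv, in portions), 50–60 °C; then THF–H2O, 25 °C
Reagents that add atoms: trifluoroacetic acid, OC(=O)C(F)(F)F; trifluoroacetic anhydride, O=C(OC(=O)C(F)(F)F)C(F)(F)F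
Why: Proposed new method: each ketone oxygen should bind divalent palladium and hold it over an ortho C–H bond, which is cleaved by trifluoroacetate-assisted concerted metalation–deprotonation to a five-membered palladacycle; K2S2O8 oxidises this to a tetravalent palladium trifluoroacetate, C–O reductive elimination releases the aryl trifluoroacetate together with divalent palladium, and the cycle should run twice at each ketone. The closest known reaction type is the ketone-directed ortho C–H hydroxylation of simple aryl ketones with Pd(OAc)2 or [RuCl2(p-cymene)]2 and persulfate or hypervalent iodine oxidants in trifluoroacetic acid and its anhydride, established for a single unhindered ortho position; exhaustive oxidation of four positions that each have a second neighbouring substituent is the unproven extension. No ring is closed and no stereocentre is formed. Site selectivity is secured by the substrate, because positions 2 and 6 of ring A and positions 4 and 6 of ring B carry the only aromatic hydrogens of 9 and are the only carbons a ketone-bound metal can reach through a five-membered palladacycle. Chemoselectivity against oxidation of the doubly benzylic bridging methylene and of the phenols rests on masking: the ring B position 2 hydroxyl is trifluoroacetylated before the oxidant is added and every new oxygen emerges as an electron-poor ester, so neither ring becomes an oxidisable free phloroglucinol until aqueous work-up cleaves all five esters. The growing deactivation of both rings is met by a high Pd(OAc)2 loading, K2S2O8 added in portions and continued heating until the partly oxidised intermediates are consumed.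

Compound list
1 | 2-methylanisole | COc1ccccc1C | starting material
2 | butanoyl chloride | CCCC(Cl)=O | starting material
3 | 1-(4-methoxy-3-methylphenyl)butan-1-one | CCCC(=O)c1ccc(OC)c(C)c1 | intermediate
4 | 1-[3-(chloromethyl)-4-methoxy-5-methylphenyl]butan-1-one | CCCC(=O)c1cc(C)c(OC)c(CCl)c1 | intermediate
5 | 2-methylphenol | Cc1ccccc1O | starting material
6 | propanoyl chloride | CCC(Cl)=O | starting material
7 | 2-methylphenyl propanoate (formed in the flask, not isolated) | CCC(=O)Oc1ccccc1C | intermediate
8 | 1-(4-hydroxy-3-methylphenyl)propan-1-one | CCC(=O)c1ccc(O)c(C)c1 | intermediate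
9 | 1-[3-[(5-butanoyl-2-methoxy-3-methylphenyl)methyl]-4-hydroxy-5-methylphenyl]propan-1-one | CCCC(=O)c1cc(C)c(OC)c(Cc2cc(C(=O)CC)cc(C)c2O)c1 | intermediate
10 | [2-[(5-butanoyl-2-methoxy-3-methylphenyl)methyl]-6-methyl-4-propanoylphenyl] 2,2,2-trifluoroacetate (trifluoroacetate of the ring B phenol of 9, not isolated) | CCCC(=O)c1cc(C)c(OC)c(Cc2cc(C(=O)CC)cc(C)c2OC(=O)C(F)(F)F)c1 | intermediate
11 | pentakis(trifluoroacetate) of 12, in which all five phenolic oxygens (two on ring A, three on ring B) carry COCF3 (not isolated) | CCCC(=O)c1c(OC(=O)C(F)(F)F)c(C)c(OC)c(Cc2c(OC(=O)C(F)(F)F)c(C)c(OC(=O)C(F)(F)F)c(C(=O)CC)c2OC(=O)C(F)(F)F)c1OC(=O)C(F)(F)F | intermediate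
12 | 1-[3-[(3-butanoyl-2,4-dihydroxy-6-methoxy-5-methylphenyl)methyl]-2,4,6-trihydroxy-5-methylphenyl]propan-1-one | CCCC(=O)c1c(O)c(C)c(OC)c(Cc2c(O)c(C)c(O)c(C(=O)CC)c2O)c1O | target

Total step count: 5. Longest linear sequence: 4 (steps 1, 2, 4 and 5).

Steps most likely to fail

Step 5. The oxidation may stall after one or two C–O bonds, as each new ester makes the ring poorer and the remaining sites are crowded. Sulfate radicals may also oxidise the bridging methylene, or partial loss of the ester masking may allow over-oxidation of a freed polyphenol. The fallback uses known chemistry, sets out from butanoyl chloride 2 and propanoyl chloride 6, and comes back at 12. Commercial 2-methylbenzene-1,3,5-triol is C-acylated with 2 (AlCl3, PhNO2–CH2Cl2) to 1-(2,4,6-trihydroxy-3-methylphenyl)butan-1-one F1. Its non-chelated hydroxyl para to the ketone is methylated selectively (MeI, 1 equiv, K2CO3, acetone) to 1-(2,6-dihydroxy-4-methoxy-3-methylphenyl)butan-1-one F2. The same acylation with 6 gives 1-(2,4,6-trihydroxy-3-methylphenyl)propan-1-one F3. Each of these two acylphloroglucinols has a single free ring carbon, which corresponds to position 5 of ring A and position 1 of ring B. Their condensation with aqueous formaldehyde in dilute aqueous KOH at room temperature, the classical methylene bridging of acylphloroglucinols, should give 12, to be separated from the two symmetrical dimers.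

Step 4. C-alkylation of the ketone-deactivated phenol may be slow, so that O-benzylation, hydrolysis or decomposition of the benzylic cation wins. The fallback sets out from 8 and 4 and comes back at 9. Bromination of 8 ortho to the hydroxyl (NBS, MeCN, 0 °C) gives 1-(3-bromo-4-hydroxy-5-methylphenyl)propan-1-one F4. Borylation of the benzylic chloride 4 (bis(pinacolato)diboron, Pd2(dba)3, tri(4-methoxyphenyl)phosphine, KOAc, toluene, 50 °C) gives 1-[4-methoxy-3-methyl-5-[(4,4,5,5-tetramethyl-1,3,2-dioxaborolan-2-yl)methyl]phenyl]butan-1-one F5. Suzuki–Miyaura coupling of the aryl bromide with the benzylic boronate (PdCl2(dppf), K2CO3, dioxane–H2O, 80 °C) then forms the bond between the bridging methylene and ring B at the carbon fixed by the bromine.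

Step 2. Electrophilic attack on the acyl-deactivated ring may be sluggish, and the product chloride may then alkylate unreacted 3 to a symmetrical diarylmethane. The fallback avoids ring substitution at this carbon, sets out from 2 and comes back at 9. Friedel–Crafts acylation of commercial 2,6-dimethylanisole with 2 (AlCl3, CH2Cl2, 0 °C) gives 1-(4-methoxy-3,5-dimethylphenyl)butan-1-one F6. Wohl–Ziegler bromination of one of its two equivalent methyl groups (NBS, 1 equiv, AIBN, PhCF3, 80 °C) gives 1-[3-(bromomethyl)-4-methoxy-5-methylphenyl]butan-1-one F7. This benzylic bromide replaces 4 in the ZnCl2-mediated benzylation of 8 and gives 9.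

Further compounds
F1 | step 5 | 1-(2,4,6-trihydroxy-3-methylphenyl)butan-1-one | CCCC(=O)c1c(O)c(C)c(O)cc1O
F2 | step 5 | 1-(2,6-dihydroxy-4-methoxy-3-methylphenyl)butan-1-one | CCCC(=O)c1c(O)c(C)c(OC)cc1O
F3 | step 5 | 1-(2,4,6-trihydroxy-3-methylphenyl)propan-1-one | CCC(=O)c1c(O)c(C)c(O)cc1O
F4 | step 4 | 1-(3-bromo-4-hydroxy-5-methylphenyl)propan-1-one | CCC(=O)c1cc(C)c(O)c(Br)c1
F5 | step 4 | 1-[4-methoxy-3-methyl-5-[(4,4,5,5-tetramethyl-1,3,2-dioxaborolan-2-yl)methyl]phenyl]butan-1-one | CCCC(=O)c1cc(C)c(OC)c(CB2OC(C)(C)C(C)(C)O2)c1
F6 | step 2 | 1-(4-methoxy-3,5-dimethylphenyl)butan-1-one | CCCC(=O)c1cc(C)c(OC)c(C)c1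
F7 | step 2 | 1-[3-(bromomethyl)-4-methoxy-5-methylphenyl]butan-1-one | CCCC(=O)c1cc(C)c(OC)c(CBr)c1
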